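**Retrosynthetic overview**

1. Ring locants: cyclohexane C1 = C(CH3)(acyl), C2 = CH(3-oxobutyl), C3 = C(CH3)2; the C1 methyl and the C2 hydrogen are cis. The last operations are acetylation of the primary glycerol OH and one acid step that frees the methyl ketone and the glycerol diol.
2. Key disconnection: ring bond C1–C2, leading back to the acyclic tertiary α-chloro ketone 23. The only ring of the target is closed by a 6-exo-trig radical cyclization inside a photoexcited flavin-dependent ene-reductase, which should set both ring stereocentres and deliver the oxidation level of the target directly.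
3. Enabling feature: C1 is α to the exocyclic ketone (a carbonyl-stabilised tertiary radical from a C–Cl bond); C2 and the first CH2 of the oxobutyl chain carry only C and H (the two carbons of an unactivated alkene); the gem-dimethyl carbon C3 next to that alkene favours closure.
4. 23 comes from decarboxylative chlorination after C-alkylation of the α-methyl β-keto allyl ester 20 with alkenyl iodide 11, two fragments of similar size. 20 derives from (R)-citronellic acid and (S)-solketal, which bring the two remote stereocentres; 11 derives from isobutyronitrile, 1-bromo-3-chloropropane and a ketal-protected C4 Wittig salt.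

Key step: step 12

Remark on the chemistry: compounds 19–23 are carried as mixtures of epimers at carbons that later become planar (ketone, enol or radical). The (Z)-alkene expected in 10, 11 and 21–23 is consumed in step 12, so its geometry is not critical.

**Route**

Step 1
Reactants: 1 isobutyronitrile; 2 1-bromo-3-chloropropane
Product: 4 5-chloro-2,2-dimethylpentanenitrile, via lithiated isobutyronitrile 3 (not isolated)
Conditions: LiN(iPr)2 (LDA), THF, −78 °C; then 2, −78 °C → rt
Reagents that add atoms: none
Why: α-Alkylation of a nitrile anion, in which the lithiated nitrile displaces bromide (a far better leaving group than chloride) by SN2 and so builds the gem-dimethyl quaternary carbon (future ring C3) while the chloride is kept for later.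

Step 2
Reactants: 4 5-chloro-2,2-dimethylpentanenitrile
Product: 6 5-chloro-2,2-dimethylpentanal, via N-aluminoimine 5 (not isolated)
Conditions: iBu2AlH (DIBAL-H), CH2Cl2, −78 °C; then 1 M aq HCl, 0 °C → rt
Reagents that add atoms: water (O)
Why: Partial reduction of a nitrile with DIBAL-H stops at the N-aluminoimine, which should hydrolyse on acidic work-up to the non-enolisable neopentyl aldehyde while the primary chloride stays untouched.

Step 3
Reactants: 7 2-(2-bromoethyl)-2-methyl-1,3-dioxolane
Product: 8 [2-(2-methyl-1,3-dioxolan-2-yl)ethyl]triphenylphosphonium bromide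
Conditions: PPh3, MeCN, reflux
Reagents that add atoms: triphenylphosphine (c1ccc(cc1)P(c1ccccc1)c1ccccc1)
Why: SN2 quaternisation of triphenylphosphine by a primary bromide (phosphonium salt formation) under neutral conditions that the ketal tolerates.

Step 4
Reactants: 8 [2-(2-methyl-1,3-dioxolan-2-yl)ethyl]triphenylphosphonium bromide; 6 5-chloro-2,2-dimethylpentanal
Product: 10 2-[(2Z)-7-chloro-4,4-dimethylhept-2-en-1-yl]-2-methyl-1,3-dioxolane, via phosphonium ylide 9 (not isolated)
Conditions: NaN(SiMe3)2, THF, −78 → 0 °C; then 6, −78 °C → rt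
Reagents that add atoms: none
Why: Wittig olefination of an α-quaternary aldehyde with a non-stabilised ylide under lithium-free conditions should give mainly the (Z)-alkene, which carries the masked 3-oxobutyl chain.

Step 5
Reactants: 10 2-[(2Z)-7-chloro-4,4-dimethylhept-2-en-1-yl]-2-methyl-1,3-dioxolane
Product: 11 2-[(2Z)-7-iodo-4,4-dimethylhept-2-en-1-yl]-2-methyl-1,3-dioxolane
Conditions: NaI, acetone, reflux
Reagents that add atoms: sodium iodide ([Na+].[I-])
Why: Finkelstein halide exchange, driven by precipitation of NaCl, should give the more reactive primary iodide for the fragment union.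

Step 6
Reactants: 12 (R)-citronellic acid; 13 (S)-solketal
Product: 14 [(4R)-2,2-dimethyl-1,3-dioxolan-4-yl]methyl (3R)-3,7-dimethyloct-6-enoate
Conditions: DCC, DMAP (cat.), CH2Cl2, 0 °C → rt
Reagents that add atoms: none
Why: Steglich esterification joins two purchased building blocks, which supply the C-3 methyl stereocentre and the glycerol stereocentre of the target without touching either.

Step 7
Reactants: 14 [(4R)-2,2-dimethyl-1,3-dioxolan-4-yl]methyl (3R)-3,7-dimethyloct-6-enoate
Product: 16 [(4R)-2,2-dimethyl-1,3-dioxolan-4-yl]methyl (3R)-3-methyl-6-oxohexanoate, via secondary ozonide 15 (not isolated)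
Conditions: O3, CH2Cl2, −78 °C; then PPh3, −78 °C → rt
Reagents that add atoms: ozone ([O-][O+]=O)
Why: Ozonolysis with reductive work-up should cleave the electron-rich trisubstituted alkene to the aldehyde under neutral conditions that leave the ester and the acetonide intact.

Step 8
Reactants: 16 [(4R)-2,2-dimethyl-1,3-dioxolan-4-yl]methyl (3R)-3-methyl-6-oxohexanoate; 17 allyl propanoate
Product: 19 1-allyl 8-{[(4R)-2,2-dimethyl-1,3-dioxolan-4-yl]methyl} (6R)-3-hydroxy-2,6-dimethyloctanedioate (diastereomer mixture at C2/C3), via lithium ester enolate 18 (not isolated)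
Conditions: LiN(iPr)2, 17, THF, −78 °C; then 16, −78 °C; AcOH quench at −78 °C
Reagents that add atoms: none
Why: Aldol addition of a lithium ester enolate to the aldehyde at −78 °C (faster than attack on the ester) forms the C–C bond next to the future ketone, and the two new stereocentres need no control because both are erased in steps 9 to 12.

Step 9
Reactants: 19 1-allyl 8-{[(4R)-2,2-dimethyl-1,3-dioxolan-4-yl]methyl} (6R)-3-hydroxy-2,6-dimethyloctanedioate
Product: 20 1-allyl 8-{[(4R)-2,2-dimethyl-1,3-dioxolan-4-yl]methyl} (6R)-2,6-dimethyl-3-oxooctanedioate (C2 epimers)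
Conditions: Dess–Martin periodinane, CH2Cl2, 0 °C → rt
Reagents that add atoms: none
Why: Dess–Martin oxidation should convert the secondary β-hydroxy ester into the β-keto ester under near-neutral conditions that the acetonide tolerates.

Step 10
Reactants: 20 1-allyl 8-{[(4R)-2,2-dimethyl-1,3-dioxolan-4-yl]methyl} (6R)-2,6-dimethyl-3-oxooctanedioate; 11 2-[(2Z)-7-iodo-4,4-dimethylhept-2-en-1-yl]-2-methyl-1,3-dioxolane
Product: 21 1-allyl 8-{[(4R)-2,2-dimethyl-1,3-dioxolan-4-yl]methyl} (6R)-2-[(5Z)-4,4-dimethyl-7-(2-methyl-1,3-dioxolan-2-yl)hept-5-en-1-yl]-2,6-dimethyl-3-oxooctanedioate (C2 epimers)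
Conditions: Cs2CO3, DMF, 25 → 40 °C
Reagents that add atoms: none
Why: C-Alkylation of the caesium enolate of an α-methyl β-keto ester with a primary iodide (acetoacetic ester alkylation) unites the two fragments at the carbon that becomes ring C1, whose configuration is irrelevant at this stage.

Step 11
Reactants: 21 1-allyl 8-{[(4R)-2,2-dimethyl-1,3-dioxolan-4-yl]methyl} (6R)-2-[(5Z)-4,4-dimethyl-7-(2-methyl-1,3-dioxolan-2-yl)hept-5-en-1-yl]-2,6-dimethyl-3-oxooctanedioate
Product: 23 [(4R)-2,2-dimethyl-1,3-dioxolan-4-yl]methyl (3R,12Z)-7-chloro-3,7,11,11-tetramethyl-14-(2-methyl-1,3-dioxolan-2-yl)-6-oxotetradec-12-enoate (C7 epimers), via β-keto acid 22 (not isolated)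
Conditions: Pd(PPh3)4 (3 mol %), morpholine (1.1 equiv), THF, 0 °C; then N-chlorosuccinimide, toluene, 0 °C → rt
Reagents that add atoms: N-chlorosuccinimide (O=C1CCC(=O)N1Cl)
Why: Palladium-catalysed allyl transfer to morpholine (Tsuji–Trost deallylation) frees the β-keto acid, and its decarboxylative chlorination places chlorine regiospecifically on the tertiary α-carbon because loss of CO2 generates the enol only there, with the 4-allylmorpholine formed acting as the amine base.

Step 12
Reactants: 23 [(4R)-2,2-dimethyl-1,3-dioxolan-4-yl]methyl (3R,12Z)-7-chloro-3,7,11,11-tetramethyl-14-(2-methyl-1,3-dioxolan-2-yl)-6-oxotetradec-12-enoate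
Product: 24 [(4R)-2,2-dimethyl-1,3-dioxolan-4-yl]methyl (3R)-3-methyl-6-oxo-6-{(1R,2S)-1,3,3-trimethyl-2-[2-(2-methyl-1,3-dioxolan-2-yl)ethyl]cyclohexyl}hexanoate
Conditions: flavin (FMN)-dependent ene-reductase of the Old Yellow Enzyme family (variant from screening), NADP+ (cat.), glucose dehydrogenase, D-glucose, KH2PO4/K2HPO4 buffer pH 8, DMSO (10 vol %), cyan LEDs (ca. 495 nm), 25 °C, under N2
Reagents that add atoms: none
Why: Proposed new method: the reduced flavin (FMN hydroquinone) of the ene-reductase forms a charge-transfer complex with the bound tertiary α-chloro ketone, cyan-light excitation transfers one electron, chloride leaves, and the carbonyl-stabilised tertiary radical (future ring C1) adds to the near alkene carbon (future ring C2) before the flavin semiquinone returns a hydrogen atom to the exocyclic radical carbon, so 24 is formed directly at the oxidation level of the target. The closest known reaction type is the photoenzymatic reductive radical cyclization of α-chloroamides onto unactivated alkenes in flavin-dependent ene-reductases, which closes five- and six-membered lactams with enzyme-set stereocentres; here it is extended to an α-chloro ketone, a fully substituted radical carbon and a carbocycle. The cyclohexane ring closes in the 6-exo-trig mode. Both new stereocentres, quaternary C1 (R) and tertiary C2 (S), arise in the same C–C bond-forming event, and the controlling element is the pose enforced by the chiral active site (ketone oxygen hydrogen-bonded to the conserved histidine/asparagine pair above the flavin, alkene folded under the radical), so the variant is to be chosen from a panel (the 12-oxophytodienoate reductases, whose natural substrate is a long-chain keto acid, are the first candidates) and refined by directed evolution for the cis (1R,2S) ring. The step needs 6-exo over 7-endo closure and ring closure faster than premature hydrogen-atom return: the gem-dimethyl carbon in the tether (gem-dialkyl effect) and the 1,2-disubstituted alkene favour exo attack, and the hindered tertiary radical should accept a hydrogen atom only slowly. Both C7 epimers of 23 and either alkene geometry give the same planar radical, so the precursor needs no stereochemical information at the reacting carbons.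

Step 13
Reactants: 24 [(4R)-2,2-dimethyl-1,3-dioxolan-4-yl]methyl (3R)-3-methyl-6-oxo-6-{(1R,2S)-1,3,3-trimethyl-2-[2-(2-methyl-1,3-dioxolan-2-yl)ethyl]cyclohexyl}hexanoate
Product: 25 (2R)-2,3-dihydroxypropyl (3R)-3-methyl-6-oxo-6-[(1R,2S)-1,3,3-trimethyl-2-(3-oxobutyl)cyclohexyl]hexanoate
Conditions: 1 M aq HCl/THF (1:4), 0 °C → rt
Reagents that add atoms: water (O)
Why: Acid-catalysed acetal hydrolysis should remove the ethylene ketal and the acetonide in one operation, and no stereocentre is at risk because ring C1 is quaternary and ring C2 and the chain methine are not α to a carbonyl.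

Step 14
Reactants: 25 (2R)-2,3-dihydroxypropyl (3R)-3-methyl-6-oxo-6-[(1R,2S)-1,3,3-trimethyl-2-(3-oxobutyl)cyclohexyl]hexanoate
Product: 26 (2R)-3-(acetyloxy)-2-hydroxypropyl (3R)-3-methyl-6-oxo-6-[(1R,2S)-1,3,3-trimethyl-2-(3-oxobutyl)cyclohexyl]hexanoate (target)
Conditions: AcCl (1.05 equiv), 2,4,6-collidine, CH2Cl2, −78 °C
Reagents that add atoms: acetyl chloride (CC(Cl)=O)
Why: Regioselective acylation of the primary over the secondary hydroxyl with acetyl chloride and a hindered pyridine base at low temperature should give the 1,3-diacylglycerol, which is also the thermodynamically preferred acyl arrangement.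

**Compound list**

1 | isobutyronitrile (2-methylpropanenitrile) | CC(C)C#N | starting material
2 | 1-bromo-3-chloropropane | ClCCCBr | starting material
3 | lithiated isobutyronitrile (lithium keteniminate) | CC(C)=C=N[Li] | intermediate
4 | 5-chloro-2,2-dimethylpentanenitrile | N#CC(C)(C)CCCCl | intermediate
5 | N-(diisobutylalumanyl)-5-chloro-2,2-dimethylpentan-1-imine | CC(C)C[Al](CC(C)C)N=CC(C)(C)CCCCl | intermediate
6 | 5-chloro-2,2-dimethylpentanal | O=CC(C)(C)CCCCl | intermediate
7 | 2-(2-bromoethyl)-2-methyl-1,3-dioxolane | CC1(CCBr)OCCO1 | starting material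
8 | [2-(2-methyl-1,3-dioxolan-2-yl)ethyl]triphenylphosphonium bromide | CC1(CC[P+](c2ccccc2)(c2ccccc2)c2ccccc2)OCCO1.[Br-] | intermediate
9 | [2-(2-methyl-1,3-dioxolan-2-yl)ethylidene]triphenylphosphorane | CC1(CC=P(c2ccccc2)(c2ccccc2)c2ccccc2)OCCO1 | intermediate
10 | 2-[(2Z)-7-chloro-4,4-dimethylhept-2-en-1-yl]-2-methyl-1,3-dioxolane | CC1(C/C=C\C(C)(C)CCCCl)OCCO1 | intermediate
11 | 2-[(2Z)-7-iodo-4,4-dimethylhept-2-en-1-yl]-2-methyl-1,3-dioxolane | CC1(C/C=C\C(C)(C)CCCI)OCCO1 | intermediate
12 | (R)-citronellic acid, (3R)-3,7-dimethyloct-6-enoic acid | CC(C)=CCC[C@@H](C)CC(=O)O | starting material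
13 | (S)-solketal, [(4S)-2,2-dimethyl-1,3-dioxolan-4-yl]methanol | OC[C@H]1COC(C)(C)O1 | starting material
14 | [(4R)-2,2-dimethyl-1,3-dioxolan-4-yl]methyl (3R)-3,7-dimethyloct-6-enoate | CC(C)=CCC[C@@H](C)CC(=O)OC[C@H]1COC(C)(C)O1 | intermediate
15 | secondary ozonide of 14 (3,3-dimethyl-1,2,4-trioxolane carrying the ester chain at C5) | CC1(C)OOC(CC[C@@H](C)CC(=O)OC[C@H]2COC(C)(C)O2)O1 | intermediate
16 | [(4R)-2,2-dimethyl-1,3-dioxolan-4-yl]methyl (3R)-3-methyl-6-oxohexanoate | O=CCC[C@@H](C)CC(=O)OC[C@H]1COC(C)(C)O1 | intermediate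
17 | allyl propanoate (prop-2-en-1-yl propanoate) | CCC(=O)OCC=C | starting material
18 | lithium enolate of allyl propanoate | CC=C(O[Li])OCC=C | intermediate
19 | 1-allyl 8-{[(4R)-2,2-dimethyl-1,3-dioxolan-4-yl]methyl} (6R)-3-hydroxy-2,6-dimethyloctanedioate (mixture at C2 and C3) | C=CCOC(=O)C(C)C(O)CC[C@@H](C)CC(=O)OC[C@H]1COC(C)(C)O1 | intermediate
20 | 1-allyl 8-{[(4R)-2,2-dimethyl-1,3-dioxolan-4-yl]methyl} (6R)-2,6-dimethyl-3-oxooctanedioate (C2 epimers) | C=CCOC(=O)C(C)C(=O)CC[C@@H](C)CC(=O)OC[C@H]1COC(C)(C)O1 | intermediate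
21 | 1-allyl 8-{[(4R)-2,2-dimethyl-1,3-dioxolan-4-yl]methyl} (6R)-2-[(5Z)-4,4-dimethyl-7-(2-methyl-1,3-dioxolan-2-yl)hept-5-en-1-yl]-2,6-dimethyl-3-oxooctanedioate (C2 epimers) | C=CCOC(=O)C(C)(CCCC(C)(C)/C=C\CC1(C)OCCO1)C(=O)CC[C@@H](C)CC(=O)OC[C@H]2COC(C)(C)O2 | intermediate
22 | (6R)-2-[(5Z)-4,4-dimethyl-7-(2-methyl-1,3-dioxolan-2-yl)hept-5-en-1-yl]-8-{[(4R)-2,2-dimethyl-1,3-dioxolan-4-yl]methoxy}-2,6-dimethyl-3,8-dioxooctanoic acid (C2 epimers) | OC(=O)C(C)(CCCC(C)(C)/C=C\CC1(C)OCCO1)C(=O)CC[C@@H](C)CC(=O)OC[C@H]2COC(C)(C)O2 | intermediate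
23 | [(4R)-2,2-dimethyl-1,3-dioxolan-4-yl]methyl (3R,12Z)-7-chloro-3,7,11,11-tetramethyl-14-(2-methyl-1,3-dioxolan-2-yl)-6-oxotetradec-12-enoate (C7 epimers) | CC(Cl)(CCCC(C)(C)/C=C\CC1(C)OCCO1)C(=O)CC[C@@H](C)CC(=O)OC[C@H]2COC(C)(C)O2 | intermediate
24 | [(4R)-2,2-dimethyl-1,3-dioxolan-4-yl]methyl (3R)-3-methyl-6-oxo-6-{(1R,2S)-1,3,3-trimethyl-2-[2-(2-methyl-1,3-dioxolan-2-yl)ethyl]cyclohexyl}hexanoate | CC1(CC[C@H]2C(C)(C)CCC[C@@]2(C)C(=O)CC[C@@H](C)CC(=O)OC[C@H]3COC(C)(C)O3)OCCO1 | intermediate
25 | (2R)-2,3-dihydroxypropyl (3R)-3-methyl-6-oxo-6-[(1R,2S)-1,3,3-trimethyl-2-(3-oxobutyl)cyclohexyl]hexanoate | CC(=O)CC[C@H]1C(C)(C)CCC[C@@]1(C)C(=O)CC[C@@H](C)CC(=O)OC[C@H](O)CO | intermediate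
26 | (2R)-3-(acetyloxy)-2-hydroxypropyl (3R)-3-methyl-6-oxo-6-[(1R,2S)-1,3,3-trimethyl-2-(3-oxobutyl)cyclohexyl]hexanoate | CC(=O)CC[C@H]1C(C)(C)CCC[C@@]1(C)C(=O)CC[C@@H](C)CC(=O)OC[C@H](O)COC(C)=O | target

**Step count and risks**

Total step count: 14. Longest linear sequence: 9 steps (steps 6 to 14 from 12; equally steps 1, 2, 4, 5 and 10 to 14 from 1).

Steps most likely to fail:

1. Step 12 (Proposed new method). The hydrogen atom may return to the tertiary radical before ring closure (plain dechlorination). Closure may occur at the far alkene carbon to give a seven-membered ring. The enzyme may discriminate the faces poorly or bind the long substrate weakly. The fallback uses known chemistry, sets out from 23 and comes back at 24. It is a tin hydride-mediated reductive radical cyclization (Bu3SnH added slowly, AIBN, benzene, 80 °C), a known 6-exo closure of α-halo ketone radicals without reagent control over the ring stereocentres. It should give 24 together with the (1S,2R)-cyclohexyl diastereomer F1, the (1R,2R)-cyclohexyl diastereomer F2 and the (1S,2S)-cyclohexyl diastereomer F3. Because the two remote stereocentres are fixed, all four are diastereomers, and 24 would be isolated by preparative HPLC (on a chiral stationary phase if needed) before the route continues with step 13.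

2. Step 11. Carbon dioxide may be lost and the enol protonated before chlorine transfer, leaving the unchlorinated ketone. The allyl group may also be transferred to carbon after decarboxylation during the deallylation. The fallback sets out from 21 (through acid 22) and comes back at 23, and separates decarboxylation from halogenation. Acid 22 is silylated with N,O-bis(trimethylsilyl)acetamide to the trimethylsilyl β-keto carboxylate F4. Heating (toluene, 80–100 °C) should expel CO2 with silyl transfer to oxygen and give regiospecifically the tetrasubstituted trimethylsilyl enol ether F5. F5 is then chlorinated with N-chlorosuccinimide (THF, 0 °C) to 23.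

3. Step 13. The acyl group may migrate from the primary to the secondary oxygen of the freed diol under acid, or the ethylene ketal may hydrolyse incompletely. The fallback sets out from 24 and comes back at 25, using two selective operations in place of one global hydrolysis. Exchange of the ethylene ketal onto acetone (pyridinium p-toluenesulfonate, dry acetone, reflux) keeps the acetonide intact in the acetone medium and should give the diketone acetonide F6. The acetonide is then cleaved with B(OH)3 in 2-methoxyethanol at 100 °C, where the borate ester formed blocks acyl migration, and evaporation with methanol releases 25.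

Further compounds
F1 | step 12 | [(4R)-2,2-dimethyl-1,3-dioxolan-4-yl]methyl (3R)-3-methyl-6-oxo-6-{(1S,2R)-1,3,3-trimethyl-2-[2-(2-methyl-1,3-dioxolan-2-yl)ethyl]cyclohexyl}hexanoate | CC1(CC[C@@H]2C(C)(C)CCC[C@]2(C)C(=O)CC[C@@H](C)CC(=O)OC[C@H]3COC(C)(C)O3)OCCO1
F2 | step 12 | [(4R)-2,2-dimethyl-1,3-dioxolan-4-yl]methyl (3R)-3-methyl-6-oxo-6-{(1R,2R)-1,3,3-trimethyl-2-[2-(2-methyl-1,3-dioxolan-2-yl)ethyl]cyclohexyl}hexanoate | CC1(CC[C@@H]2C(C)(C)CCC[C@@]2(C)C(=O)CC[C@@H](C)CC(=O)OC[C@H]3COC(C)(C)O3)OCCO1
F3 | step 12 | [(4R)-2,2-dimethyl-1,3-dioxolan-4-yl]methyl (3R)-3-methyl-6-oxo-6-{(1S,2S)-1,3,3-trimethyl-2-[2-(2-methyl-1,3-dioxolan-2-yl)ethyl]cyclohexyl}hexanoate | CC1(CC[C@H]2C(C)(C)CCC[C@]2(C)C(=O)CC[C@@H](C)CC(=O)OC[C@H]3COC(C)(C)O3)OCCO1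
F4 | step 11 | trimethylsilyl ester of acid 22 (trimethylsilyl β-keto carboxylate, C2 epimers) | C[Si](C)(C)OC(=O)C(C)(CCCC(C)(C)/C=C\CC1(C)OCCO1)C(=O)CC[C@@H](C)CC(=O)OC[C@H]2COC(C)(C)O2
F5 | step 11 | [(4R)-2,2-dimethyl-1,3-dioxolan-4-yl]methyl (3R,12Z)-3,7,11,11-tetramethyl-14-(2-methyl-1,3-dioxolan-2-yl)-6-[(trimethylsilyl)oxy]tetradeca-6,12-dienoate (enol ether E/Z mixture) | C[Si](C)(C)OC(CC[C@@H](C)CC(=O)OC[C@H]1COC(C)(C)O1)=C(C)CCCC(C)(C)/C=C\CC2(C)OCCO2
F6 | step 13 | [(4R)-2,2-dimethyl-1,3-dioxolan-4-yl]methyl (3R)-3-methyl-6-oxo-6-[(1R,2S)-1,3,3-trimethyl-2-(3-oxobutyl)cyclohexyl]hexanoate | CC(=O)CC[C@H]1C(C)(C)CCC[C@@]1(C)C(=O)CC[C@@H](C)CC(=O)OC[C@H]2COC(C)(C)O2
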